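Everything rests on cutting the two tetrasubstituted ring olefins of the target, C10=C11 and C14=C15 (squalene numbering): the double bonds of the two cyclohexene rings, each beside a quaternary carbon (C6, C19), on either side of the C12–C13 bridge. Each olefin is traced back to a 1,6-diketone, so one double intramolecular McMurry coupling closes both cyclohexenes at once from a C2-symmetric tetraketone: a 1,4-diketone (C11, C14) slung between two preformed oxepanes, each bearing a trans 3-oxobutyl arm (methyl ketones C10, C15) and a silyl-protected C3 or C22 hydroxyl. Two-directional synthesis builds this precursor from one oxepane ketone; desilylation and mono-oxidation finish.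

Key step: step 12

Numbering: squalene locants are used for the C30 skeleton (hydroxy half C2–C11, bridge C12–C13, keto half C14–C23); in the monocyclic intermediates C2–C7 coincide with the oxepane locants O1, C2 (gem-dimethyl), C3 (carbinol), C6 (quaternary), C7 (ring CH).

Assumption: (R)-TRIP is taken to direct allyl transfer to the Re face of aldehyde 9, the sense it shows with simple aldehydes; if this substrate behaves oppositely, the (S)-acid is used instead.

Step 1
Reactants: 1 nerol [(2Z)-3,7-dimethylocta-2,6-dien-1-ol]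
Product: 3 neryl chloride [(2Z)-1-chloro-3,7-dimethylocta-2,6-diene], via neryl mesylate 2 (not isolated)
Conditions: MsCl, 2,4,6-collidine, LiCl, DMF, 0 °C
Reagents that add atoms: lithium chloride, [Li+].[Cl-]
Why: The alcohol is mesylated in situ and the primary allylic mesylate is displaced by chloride in an SN2 reaction without passing through an allyl cation, so neither allylic transposition nor loss of the Z geometry is expected (mesylation–chloride displacement).

Step 2
Reactants: 3 neryl chloride; 4 bis(pinacolato)diboron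
Product: 5 neryl pinacol boronate {2-[(2Z)-3,7-dimethylocta-2,6-dien-1-yl]-4,4,5,5-tetramethyl-1,3,2-dioxaborolane}
Conditions: Pd2(dba)3 (1 mol%), THF, 60 °C
Reagents that add atoms: none
Why: Miyaura-type palladium-catalysed allylic borylation: zerovalent palladium adds oxidatively to the allylic chloride, the π-allyl complex transmetallates with the diboron and boron is delivered to the unsubstituted terminus before syn–anti exchange at the fully substituted terminus can erode the Z geometry.

Step 3
Reactants: 6 ethyl levulinate (ethyl 4-oxopentanoate)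
Product: 7 ethyl 3-(2-methyl-1,3-dioxolan-2-yl)propanoate
Conditions: HOCH2CH2OH, TsOH·H2O (cat.), toluene, reflux, Dean–Stark trap
Reagents that add atoms: ethylene glycol, OCCO
Why: Acid-catalysed ketalisation with azeotropic removal of water protects the ketone as its dioxolane while the ester does not react.

Step 4
Reactants: 7 ethyl 3-(2-methyl-1,3-dioxolan-2-yl)propanoate
Product: 9 3-(2-methyl-1,3-dioxolan-2-yl)propanal, via aluminium hemiacetal 8 (not isolated)
Conditions: i-Bu2AlH (DIBAL-H, 1.05 equiv), CH2Cl2, −78 °C; then MeOH, aq. potassium sodium tartrate (KNaC4H4O6)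
Reagents that add atoms: none
Why: One hydride is transferred to the ester and the tetrahedral aluminium hemiacetal 8 persists at −78 °C, collapsing to the aldehyde only on aqueous work-up (partial ester reduction), while the ketal is inert.

Step 5
Reactants: 5 neryl pinacol boronate; 9 3-(2-methyl-1,3-dioxolan-2-yl)propanal
Product: 11 (3S,4S)-4-ethenyl-4,8-dimethyl-1-(2-methyl-1,3-dioxolan-2-yl)non-7-en-3-ol, via pinacol borate 10 (not isolated)
Conditions: (R)-TRIP [(R)-3,3'-bis(2,4,6-triisopropylphenyl)-1,1'-binaphthyl-2,2'-diyl hydrogen phosphate, 5 mol%], 4 Å molecular sieves, toluene, −30 to 0 °C; then aq. NaHCO3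
Reagents that add atoms: none
Why: Chiral phosphoric acid-catalysed allylboration through a closed six-membered chair transition state: the acid, bound to a boronate oxygen and to the formyl hydrogen, directs the allyl group to the Re face of the aldehyde and so sets the carbinol carbon (later C7) as S, while the Z geometry of 5 places the homoprenyl chain syn to the new hydroxyl and thereby fixes the adjacent quaternary carbon (later C6) as S.

Step 6
Reactants: 11 (3S,4S)-4-ethenyl-4,8-dimethyl-1-(2-methyl-1,3-dioxolan-2-yl)non-7-en-3-ol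
Product: 12 (3S,4S)-6-[(2R)-3,3-dimethyloxiran-2-yl]-4-ethenyl-4-methyl-1-(2-methyl-1,3-dioxolan-2-yl)hexan-3-ol
Conditions: D-fructose-derived Shi ketone (1,2:4,5-di-O-isopropylidene-β-D-erythro-2,3-hexodiulo-2,6-pyranose, 0.3 equiv), Oxone (2KHSO5·KHSO4·K2SO4), K2CO3, Bu4NHSO4, aq. Na2B4O7/Na2H2EDTA buffer, MeCN–CH2(OMe)2, 0 °C
Reagents that add atoms: potassium peroxymonosulfate (the oxidant in Oxone), [K+].[O-]S(=O)(=O)OO
Why: Shi asymmetric epoxidation: the dioxirane generated from the D-fructose-derived ketone transfers oxygen through a spiro transition state to one face of the electron-rich trisubstituted olefin under reagent control, which sets the (R)-epoxide carbon (later C3), whereas the hindered monosubstituted vinyl group is a poor substrate and material from the minor enantiomer of 11 becomes a separable diastereomer.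

Step 7
Reactants: 12 (3S,4S)-6-[(2R)-3,3-dimethyloxiran-2-yl]-4-ethenyl-4-methyl-1-(2-methyl-1,3-dioxolan-2-yl)hexan-3-ol
Product: 13 (3R,6S,7S)-6-ethenyl-2,2,6-trimethyl-7-[2-(2-methyl-1,3-dioxolan-2-yl)ethyl]oxepan-3-ol
Conditions: camphorsulfonic acid (10 mol%), CH2Cl2, 0 °C
Reagents that add atoms: none
Why: Acid-catalysed intramolecular epoxide opening in the 7-endo mode: the secondary hydroxyl attacks the protonated epoxide at its gem-dimethyl carbon, which bears most of the developing positive charge, and because the C3–O bond is not broken the epoxide configuration is carried over unchanged into the C3 carbinol of the oxepane.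

Step 8
Reactants: 13 (3R,6S,7S)-6-ethenyl-2,2,6-trimethyl-7-[2-(2-methyl-1,3-dioxolan-2-yl)ethyl]oxepan-3-ol
Product: 14 tert-butyl{[(3R,6S,7S)-6-ethenyl-2,2,6-trimethyl-7-[2-(2-methyl-1,3-dioxolan-2-yl)ethyl]oxepan-3-yl]oxy}dimethylsilane
Conditions: TBSOTf, 2,6-lutidine, CH2Cl2, −78 °C
Reagents that add atoms: tert-butyldimethylsilyl trifluoromethanesulfonate, CC(C)(C)[Si](C)(C)OS(=O)(=O)C(F)(F)F
Why: Silylation with the silyl triflate and a hindered pyridine base protects the neopentyl-type secondary alcohol at low temperature, at which the ketone-derived dioxolane is not attacked.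

Step 9
Reactants: 14 tert-butyl{[(3R,6S,7S)-6-ethenyl-2,2,6-trimethyl-7-[2-(2-methyl-1,3-dioxolan-2-yl)ethyl]oxepan-3-yl]oxy}dimethylsilane
Product: 15 1-[(3R,6R,7S)-3-{[tert-butyl(dimethyl)silyl]oxy}-2,2,6-trimethyl-7-[2-(2-methyl-1,3-dioxolan-2-yl)ethyl]oxepan-6-yl]ethan-1-one
Conditions: PdCl2 (10 mol%), Cu(OAc)2·H2O (20 mol%), O2 (1 atm), N,N-dimethylacetamide–H2O 7:1, 25–40 °C
Reagents that add atoms: water, O
Why: Tsuji–Wacker oxidation: Markovnikov hydroxypalladation of the monosubstituted vinyl group by divalent palladium followed by β-hydride elimination and tautomerisation gives the methyl ketone, and the acetate-buffered chloride-poor medium spares the dioxolane and the silyl ether.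

Step 10
Reactants: 15 1-[(3R,6R,7S)-3-{[tert-butyl(dimethyl)silyl]oxy}-2,2,6-trimethyl-7-[2-(2-methyl-1,3-dioxolan-2-yl)ethyl]oxepan-6-yl]ethan-1-one (two molecules)
Product: 17 1,4-bis[(3R,6R,7S)-3-{[tert-butyl(dimethyl)silyl]oxy}-2,2,6-trimethyl-7-[2-(2-methyl-1,3-dioxolan-2-yl)ethyl]oxepan-6-yl]butane-1,4-dione, via lithium enolate 16 (not isolated)
Conditions: LiN(i-Pr)2 (LDA, commercial solution, 1.1 equiv), THF, −78 °C; then CuCl2 (1.1 equiv), DMF, −78 °C to rt
Reagents that add atoms: none
Why: Oxidative enolate coupling: the acetyl methyl is the only enolisable position of 15, and one-electron oxidation of its lithium enolate by CuCl2 gives α-keto radicals that dimerise at carbon to the symmetrical 1,4-diketone (C12–C13 bond), with any residual stereoisomeric impurity diverted into separable diastereomeric dimers.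

Step 11
Reactants: 17 1,4-bis[(3R,6R,7S)-3-{[tert-butyl(dimethyl)silyl]oxy}-2,2,6-trimethyl-7-[2-(2-methyl-1,3-dioxolan-2-yl)ethyl]oxepan-6-yl]butane-1,4-dione
Product: 18 1,4-bis[(3R,6R,7S)-3-{[tert-butyl(dimethyl)silyl]oxy}-2,2,6-trimethyl-7-(3-oxobutyl)oxepan-6-yl]butane-1,4-dione (the C2-symmetric tetraketone)
Conditions: pyridinium p-toluenesulfonate (0.3 equiv), acetone–H2O 10:1, reflux
Reagents that add atoms: water, O
Why: Mild acid-catalysed ketal exchange with wet acetone liberates both methyl ketones under conditions that the hindered secondary silyl ethers and the ring ethers withstand, and the 1,4-diketone between two quaternary carbons is slow to cyclodehydrate with so weak an acid.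

Step 12
Reactants: 18 1,4-bis[(3R,6R,7S)-3-{[tert-butyl(dimethyl)silyl]oxy}-2,2,6-trimethyl-7-(3-oxobutyl)oxepan-6-yl]butane-1,4-dione
Product: 20 1,2-bis[(3R,5aS,9aS)-3-{[tert-butyl(dimethyl)silyl]oxy}-2,2,5a,7-tetramethyl-2,3,4,5,5a,8,9,9a-octahydro-1-benzoxepin-6-yl]ethane, via bis(titanium pinacolate) 19 (not isolated)
Conditions: TiCl3(DME)1.5 (about 20 equiv), Zn–Cu couple (about 50 equiv), DME, reflux 2 h; then 18 in DME by syringe pump over 36 h (final about 0.002 M), reflux 6 h more; filtration through Florisil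
Reagents that add atoms: none
Why: Low-valent titanium made from TiCl3 and the zinc–copper couple transfers single electrons to the carbonyl groups, the titanium-bound ketyls couple carbon to carbon to give the titanium pinacolate 19, and at reflux the oxophilic metal removes both oxygens to leave the C=C bond; the closest known reaction type is the intramolecular McMurry coupling of 1,6-diketones to tetrasubstituted cyclohexenes. Each of the two cyclohexene rings (C6–C7–C8–C9–C10–C11 and C19–C18–C17–C16–C15–C14) closes in the 6-exo mode, the ketyl of the methyl ketone (C10 or C15) adding to the neighbouring hindered carbonyl (C11 or C14) held on the same oxepane. No stereocentre is created, because both carbinolate carbons of each pinacolate end as sp2 carbons, and the existing centres C3, C6 and C7 (C22, C19 and C18) cannot epimerise since C6 and C19 are quaternary and the others are not α to a carbonyl. The selectivity required is that each hindered ketone pairs with its own methyl ketone and not with its 1,4-partner across C12–C13 (a cyclobutene) or with a carbonyl of the other half (rings of nine or more atoms): the kinetic preference for six-membered closure of a 1,6-diketone on adjacent ring carbons and slow addition at high dilution secure it. The silyl ethers, the tertiary ring ethers and the absence of any leaving group α to a carbonyl keep the rest of the molecule inert to the electron-rich, Lewis-acidic titanium.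

Step 13
Reactants: 20 1,2-bis[(3R,5aS,9aS)-3-{[tert-butyl(dimethyl)silyl]oxy}-2,2,5a,7-tetramethyl-2,3,4,5,5a,8,9,9a-octahydro-1-benzoxepin-6-yl]ethane
Product: 21 6,6'-(ethane-1,2-diyl)bis[(3R,5aS,9aS)-2,2,5a,7-tetramethyl-2,3,4,5,5a,8,9,9a-octahydro-1-benzoxepin-3-ol] (the C2-symmetric 3,22-diol)
Conditions: Bu4NF (TBAF, 6 equiv), THF, 50 °C
Reagents that add atoms: none
Why: Fluoride attacks silicon and cleaves both hindered secondary silyl ethers under basic conditions that leave the acid-sensitive tetrasubstituted olefins and tertiary ethers untouched.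

Step 14
Reactants: 21 6,6'-(ethane-1,2-diyl)bis[(3R,5aS,9aS)-2,2,5a,7-tetramethyl-2,3,4,5,5a,8,9,9a-octahydro-1-benzoxepin-3-ol]
Product: 22 (5aS,9aS)-6-{2-[(3R,5aS,9aS)-3-hydroxy-2,2,5a,7-tetramethyl-2,3,4,5,5a,8,9,9a-octahydro-1-benzoxepin-6-yl]ethyl}-2,2,5a,7-tetramethyl-4,5,5a,8,9,9a-hexahydro-1-benzoxepin-3(2H)-one
Conditions: Dess–Martin periodinane (0.8 equiv, added in portions), NaHCO3, CH2Cl2, 0 °C; chromatography; recovered 21 resubmitted
Reagents that add atoms: none
Why: Dess–Martin oxidation converts one of the two equivalent and mutually remote secondary carbinols (C3 or C22) into the ketone in a statistical mono-oxidation that is run with a deficit of oxidant so that the main other component is diol 21, which is separated by chromatography and resubmitted.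

Compound list
1 | nerol, (2Z)-3,7-dimethylocta-2,6-dien-1-ol | CC(C)=CCC/C(C)=C\CO | starting material
2 | neryl mesylate, (2Z)-3,7-dimethylocta-2,6-dien-1-yl methanesulfonate | CC(C)=CCC/C(C)=C\COS(C)(=O)=O | intermediate
3 | neryl chloride, (2Z)-1-chloro-3,7-dimethylocta-2,6-diene | CC(C)=CCC/C(C)=C\CCl | intermediate
4 | bis(pinacolato)diboron | CC1(C)OB(OC1(C)C)B1OC(C)(C)C(C)(C)O1 | starting material
5 | neryl pinacol boronate, 2-[(2Z)-3,7-dimethylocta-2,6-dien-1-yl]-4,4,5,5-tetramethyl-1,3,2-dioxaborolane | CC(C)=CCC/C(C)=C\CB1OC(C)(C)C(C)(C)O1 | intermediate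
6 | ethyl levulinate | CCOC(=O)CCC(C)=O | starting material
7 | ethyl 3-(2-methyl-1,3-dioxolan-2-yl)propanoate | CCOC(=O)CCC1(C)OCCO1 | intermediate
8 | aluminium hemiacetal, diisobutylaluminium 1-ethoxy-3-(2-methyl-1,3-dioxolan-2-yl)propan-1-olate | CCOC(CCC1(C)OCCO1)O[Al](CC(C)C)CC(C)C | intermediate
9 | 3-(2-methyl-1,3-dioxolan-2-yl)propanal | O=CCCC1(C)OCCO1 | intermediate
10 | pinacol borate of 11, 2-{[(3S,4S)-4-ethenyl-4,8-dimethyl-1-(2-methyl-1,3-dioxolan-2-yl)non-7-en-3-yl]oxy}-4,4,5,5-tetramethyl-1,3,2-dioxaborolane | CC1(OCCO1)CC[C@H](OB2OC(C)(C)C(C)(C)O2)[C@](C)(C=C)CCC=C(C)C | intermediate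
11 | (3S,4S)-4-ethenyl-4,8-dimethyl-1-(2-methyl-1,3-dioxolan-2-yl)non-7-en-3-ol | CC1(OCCO1)CC[C@H](O)[C@](C)(C=C)CCC=C(C)C | intermediate
12 | (3S,4S)-6-[(2R)-3,3-dimethyloxiran-2-yl]-4-ethenyl-4-methyl-1-(2-methyl-1,3-dioxolan-2-yl)hexan-3-ol | CC1(OCCO1)CC[C@H](O)[C@](C)(C=C)CC[C@H]1OC1(C)C | intermediate
13 | (3R,6S,7S)-6-ethenyl-2,2,6-trimethyl-7-[2-(2-methyl-1,3-dioxolan-2-yl)ethyl]oxepan-3-ol | CC1(OCCO1)CC[C@@H]2OC(C)(C)[C@H](O)CC[C@@]2(C)C=C | intermediate
14 | tert-butyl{[(3R,6S,7S)-6-ethenyl-2,2,6-trimethyl-7-[2-(2-methyl-1,3-dioxolan-2-yl)ethyl]oxepan-3-yl]oxy}dimethylsilane | CC1(OCCO1)CC[C@@H]2OC(C)(C)[C@H](O[Si](C)(C)C(C)(C)C)CC[C@@]2(C)C=C | intermediate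
15 | 1-[(3R,6R,7S)-3-{[tert-butyl(dimethyl)silyl]oxy}-2,2,6-trimethyl-7-[2-(2-methyl-1,3-dioxolan-2-yl)ethyl]oxepan-6-yl]ethan-1-one | CC1(OCCO1)CC[C@@H]2OC(C)(C)[C@H](O[Si](C)(C)C(C)(C)C)CC[C@@]2(C)C(C)=O | intermediate
16 | lithium enolate of 15 (lithium 1-(oxepan-6-yl)ethen-1-olate, ring substituents as in 15) | CC1(OCCO1)CC[C@@H]2OC(C)(C)[C@H](O[Si](C)(C)C(C)(C)C)CC[C@@]2(C)C(=C)O[Li] | intermediate
17 | 1,4-bis[(3R,6R,7S)-3-{[tert-butyl(dimethyl)silyl]oxy}-2,2,6-trimethyl-7-[2-(2-methyl-1,3-dioxolan-2-yl)ethyl]oxepan-6-yl]butane-1,4-dione | CC1(OCCO1)CC[C@@H]2OC(C)(C)[C@H](O[Si](C)(C)C(C)(C)C)CC[C@@]2(C)C(=O)CCC(=O)[C@]3(C)CC[C@@H](O[Si](C)(C)C(C)(C)C)C(C)(C)O[C@H]3CCC4(C)OCCO4 | intermediate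
18 | 1,4-bis[(3R,6R,7S)-3-{[tert-butyl(dimethyl)silyl]oxy}-2,2,6-trimethyl-7-(3-oxobutyl)oxepan-6-yl]butane-1,4-dione | CC(=O)CC[C@@H]1OC(C)(C)[C@H](O[Si](C)(C)C(C)(C)C)CC[C@@]1(C)C(=O)CCC(=O)[C@]1(C)CC[C@@H](O[Si](C)(C)C(C)(C)C)C(C)(C)O[C@H]1CCC(C)=O | intermediate
19 | bis(titanium pinacolate) of 18, drawn as two 2-titana-1,3-dioxolanes spanning C10/C11 and C14/C15 (other ligands on titanium not drawn; configuration at the four carbinolate carbons not defined) | CC12CC[C@@H]3OC(C)(C)[C@H](O[Si](C)(C)C(C)(C)C)CC[C@@]3(C)C1(O[Ti]O2)CCC4(O[Ti]O6)[C@]5(C)CC[C@@H](O[Si](C)(C)C(C)(C)C)C(C)(C)O[C@H]5CCC46C | intermediate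
20 | 1,2-bis[(3R,5aS,9aS)-3-{[tert-butyl(dimethyl)silyl]oxy}-2,2,5a,7-tetramethyl-2,3,4,5,5a,8,9,9a-octahydro-1-benzoxepin-6-yl]ethane | CC1=C(CCC2=C(C)CC[C@@H]3OC(C)(C)[C@H](O[Si](C)(C)C(C)(C)C)CC[C@@]23C)[C@]2(C)CC[C@@H](O[Si](C)(C)C(C)(C)C)C(C)(C)O[C@H]2CC1 | intermediate
21 | 6,6'-(ethane-1,2-diyl)bis[(3R,5aS,9aS)-2,2,5a,7-tetramethyl-2,3,4,5,5a,8,9,9a-octahydro-1-benzoxepin-3-ol] | CC1=C(CCC2=C(C)CC[C@@H]3OC(C)(C)[C@H](O)CC[C@@]23C)[C@]2(C)CC[C@@H](O)C(C)(C)O[C@H]2CC1 | intermediate
22 | (5aS,9aS)-6-{2-[(3R,5aS,9aS)-3-hydroxy-2,2,5a,7-tetramethyl-2,3,4,5,5a,8,9,9a-octahydro-1-benzoxepin-6-yl]ethyl}-2,2,5a,7-tetramethyl-4,5,5a,8,9,9a-hexahydro-1-benzoxepin-3(2H)-one | CC1=C(CCC2=C(C)CC[C@@H]3OC(C)(C)[C@H](O)CC[C@@]23C)[C@]2(C)CCC(=O)C(C)(C)O[C@H]2CC1 | target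

Total step count: 14.
Longest linear sequence: 12 steps (1 to 22 through steps 1, 2 and 5–14; the branch from 6 through steps 3, 4 and 5–14 is equally long).

The three steps most likely to fail

Step 12 (double McMurry closure). What may go wrong: deoxygenation may stall at pinacols next to the quaternary carbons, and the Lewis-acidic titanium chlorides may cyclodehydrate the 1,4-diketone to a furan. Ketyl coupling across the 1,4-diketone or between the two halves is also possible if the six-membered closure is slowed by steric hindrance. The fallback keeps the same two bonds but separates C–C bond formation from deoxygenation. It sets out from 18: SmI2 (about 10 equiv) in THF with t-BuOH at 0 °C to room temperature should effect the ketyl–carbonyl pinacol coupling in each half and give the bis(cis-1,2-diol), the tetraol F1. Thiocarbonyldiimidazole with DMAP in refluxing toluene then converts each cis-diol into its cyclic thionocarbonate, the bis(thionocarbonate) F2. Heating F2 in P(OMe)3 at about 120 °C (Corey–Winter olefination, a stereospecific syn-elimination) should return the route at 20.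

Step 7 (oxepane closure). What may go wrong: the hydroxyl may open the epoxide at the nearer secondary carbon (6-exo attack), which would give a tetrahydropyran carrying an exocyclic tertiary carbinol in place of the oxepane. Acid-induced hydride shift of the epoxide to a ketone is a second possible diversion. The fallback removes the regiochemical choice by forming the C2–O bond from a tertiary radical/cation that can only be captured in the seven-membered mode. It sets out from 12: Et2Al(TMP) (diethylaluminium 2,2,6,6-tetramethylpiperidide, 4 equiv) in toluene at 0 °C isomerises the gem-dimethyl epoxide to the isopropenyl carbinol with retention at C3, giving the allylic alcohol diol F3. TBSCl and imidazole in DMF at 0 °C silylate the less hindered allylic hydroxyl selectively, giving the mono-silyl ether F4. Markovnikov hydroalkoxylation by cobalt hydride hydrogen-atom transfer then closes the ring, which returns the route at 14. Its conditions are a Co(salen) complex of divalent cobalt (3 mol%), N-fluoro-2,4,6-trimethylpyridinium tetrafluoroborate and 1,1,3,3-tetramethyldisiloxane in PhCF3 at room temperature.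

Step 9 (Wacker oxidation). What may go wrong: hydroxypalladation may be slow at the vinyl group on the quaternary carbon or occur at the terminal carbon under the influence of the ring oxygen (aldehyde formation), and the dioxolane may be lost if the medium turns acidic. The fallback replaces the palladium chemistry by a radical hydration. It sets out from 14: Mukaiyama hydration with Co(acac)2 (20 mol%), PhSiH3 and O2 (1 atm) in THF–i-PrOH at room temperature should give the Markovnikov secondary alcohol as an epimer mixture, the carbinol F5. Dess–Martin periodinane with NaHCO3 in CH2Cl2 then oxidises both epimers to the same methyl ketone, which returns the route at 15.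

Further compounds
F1 | step 12 | 1,2-bis[(3R,5aR,9aS)-3-{[tert-butyl(dimethyl)silyl]oxy}-6,7-dihydroxy-2,2,5a,7-tetramethyldecahydro-1-benzoxepin-6-yl]ethane (cis-6,7-diols; configuration at C6 and C7 of each ring not defined) | CC1(O)CC[C@@H]2OC(C)(C)[C@H](O[Si](C)(C)C(C)(C)C)CC[C@@]2(C)C1(O)CCC3(O)[C@]4(C)CC[C@@H](O[Si](C)(C)C(C)(C)C)C(C)(C)O[C@H]4CCC3(C)O
F2 | step 12 | bis(cyclic thionocarbonate) of F1 (a 1,3-dioxolane-2-thione fused at C6/C7 of each ring) | CC12CC[C@@H]3OC(C)(C)[C@H](O[Si](C)(C)C(C)(C)C)CC[C@@]3(C)C1(OC(=S)O2)CCC4(OC(=S)O6)[C@]5(C)CC[C@@H](O[Si](C)(C)C(C)(C)C)C(C)(C)O[C@H]5CCC46C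
F3 | step 7 | (3S,4S,7R)-4-ethenyl-4,8-dimethyl-1-(2-methyl-1,3-dioxolan-2-yl)non-8-ene-3,7-diol | CC1(OCCO1)CC[C@H](O)[C@](C)(C=C)CC[C@@H](O)C(C)=C
F4 | step 7 | (3S,4S,7R)-7-{[tert-butyl(dimethyl)silyl]oxy}-4-ethenyl-4,8-dimethyl-1-(2-methyl-1,3-dioxolan-2-yl)non-8-en-3-ol | CC1(OCCO1)CC[C@H](O)[C@](C)(C=C)CC[C@@H](O[Si](C)(C)C(C)(C)C)C(C)=C
F5 | step 9 | (1RS)-1-[(3R,6S,7S)-3-{[tert-butyl(dimethyl)silyl]oxy}-2,2,6-trimethyl-7-[2-(2-methyl-1,3-dioxolan-2-yl)ethyl]oxepan-6-yl]ethan-1-ol | CC1(OCCO1)CC[C@@H]2OC(C)(C)[C@H](O[Si](C)(C)C(C)(C)C)CC[C@@]2(C)C(C)O
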